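**Retrosynthetic overview**
1. Target 34 ⇐ silyl-protected hydroazulene 31: the end game is only protecting-group exchange (two Et3Si ethers → acetates, then TBS off).
2. 31 ⇐ ynal 30 by nickel-catalysed reductive alkyne–aldehyde cyclisation (C7–C8 bond, exo-methylene, C7 carbinol); the seven-membered ring is formed last.
3. 30 ⇐ ring aldehyde 13 + side-chain allylboronate 25 by chiral phosphoric acid-catalysed allylboration (C4–C5 bond, both stereocentres), then hydroboration/oxidation of the new vinyl group.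
4. 13 ⇐ (S)-4-hydroxycyclopent-2-enone: the five-membered ring is present from the start; trans conjugate alkynylation with formyl-equivalent trapping, β-elimination, Cu–H reduction/triflation, Pd methylation.
5. 25 ⇐ Evans syn-aldol of a propanoyl imide with 4-methylpent-3-enal, vinyl addition, Pd-catalysed allylic borylation.

Assumption: azulene numbering is used for the target (C3a/C8a ring fusion, C4 carbinol, C5 side chain, C7 acetate, C8 methylidene), whose SMILES corresponds to 3aS,4R,5S,7R,8aR with a (2S,3S) side chain.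

**Ring fragment (steps 1–7)**

Step 1
Reactants: 1 (S)-4-hydroxycyclopent-2-en-1-one
Product: 2 (S)-4-[(tert-butyldimethylsilyl)oxy]cyclopent-2-en-1-one
Conditions: TBSCl, Et3N, DMAP (cat.), CH2Cl2, 0 °C
Reagents that add atoms: tert-butyldimethylsilyl chloride, CC(C)(C)[Si](C)(C)Cl
Why: Standard O-silylation of the secondary alcohol (silyl ether formation); the stereocentre is untouched and the silyloxy group later steers the conjugate addition.

Step 2
Reactants: 2 (S)-4-[(tert-butyldimethylsilyl)oxy]cyclopent-2-en-1-one; 3 ethynyltrimethylsilane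
Product: 6 tert-butyl({(3R,4S)-4-[(tert-butyldimethylsilyl)oxy]-3-[(trimethylsilyl)ethynyl]cyclopent-1-en-1-yl}oxy)dimethylsilane, via lithium acetylide 4 (not isolated), via alkynylzinc bromide 5 (not isolated)
Conditions: 3, n-BuLi, THF, −78 °C; ZnBr2, 0 °C; then 2, TBSOTf, Et2O–THF, −40 °C
Reagents that add atoms: tert-butyldimethylsilyl trifluoromethanesulfonate, CC(C)(C)[Si](C)(C)OS(=O)(=O)C(F)(F)F; n-butyllithium, [Li]CCCC (lithium of 4 only); zinc dibromide, Br[Zn]Br (zinc and bromine of 5 only)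
Why: Silyl triflate-promoted conjugate addition of an alkynylzinc halide to a cyclic enone (conjugate alkynylation with in situ enolate silylation) gives the regiodefined silyl enol ether; the alkynyl group enters anti to the C4 silyloxy group, which sets C3 (future C8a).

Step 3
Reactants: 6 tert-butyl({(3R,4S)-4-[(tert-butyldimethylsilyl)oxy]-3-[(trimethylsilyl)ethynyl]cyclopent-1-en-1-yl}oxy)dimethylsilane
Product: 7 (2R,3R,4S)-4-[(tert-butyldimethylsilyl)oxy]-2-(dimethoxymethyl)-3-[(trimethylsilyl)ethynyl]cyclopentan-1-one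
Conditions: HC(OMe)3, TMSOTf (0.2 equiv), CH2Cl2, −78 °C
Reagents that add atoms: trimethyl orthoformate, COC(OC)OC
Why: Mukaiyama-type addition of the silyl enol ether to the dimethoxycarbenium ion (Noyori acetal aldol) puts the masked formyl carbon on C2 anti to the neighbouring alkynyl group, giving the all-trans ketone and setting C2 (future C3a).

Step 4
Reactants: 7 (2R,3R,4S)-4-[(tert-butyldimethylsilyl)oxy]-2-(dimethoxymethyl)-3-[(trimethylsilyl)ethynyl]cyclopentan-1-one
Product: 8 (4R,5R)-5-(dimethoxymethyl)-4-[(trimethylsilyl)ethynyl]cyclopent-2-en-1-one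
Conditions: DBU, CH2Cl2, −20 → 0 °C
Reagents that add atoms: none
Why: E1cB β-elimination of the silyloxy group from the β-silyloxy ketone removes the controlling oxygen while the two carbon stereocentres stay as they are; low temperature and short time limit γ-deprotonation.

Step 5
Reactants: 8 (4R,5R)-5-(dimethoxymethyl)-4-[(trimethylsilyl)ethynyl]cyclopent-2-en-1-one
Product: 11 (4R,5S)-5-(dimethoxymethyl)-4-[(trimethylsilyl)ethynyl]cyclopent-1-en-1-yl trifluoromethanesulfonate, via silyl enol ether 9 (not isolated), via lithium enolate 10 (not isolated)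
Conditions: [(Ph3P)CuH]6 (5 mol % Cu), PhMe2SiH, toluene, rt; MeLi, THF, 0 °C; PhNTf2, −78 °C → rt
Reagents that add atoms: N-phenylbis(trifluoromethanesulfonimide), O=S(=O)(N(c1ccccc1)S(=O)(=O)C(F)(F)F)C(F)(F)F; dimethylphenylsilane, C[SiH](C)c1ccccc1 (silyl group of 9 only); methyllithium, [Li]C (lithium of 10 only)
Why: Copper hydride-catalysed 1,4-hydrosilylation (conjugate reduction) gives the enolate regiospecifically on the C1–C2 side, and silyl–lithium exchange followed by enolate triflation fixes it as the enol triflate; no stereocentre is formed or lost (the C5 descriptor changes from R to S only through a priority change).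

Step 6
Reactants: 11 (4R,5S)-5-(dimethoxymethyl)-4-[(trimethylsilyl)ethynyl]cyclopent-1-en-1-yl trifluoromethanesulfonate
Product: 12 {[(1R,5S)-5-(dimethoxymethyl)-4-methylcyclopent-3-en-1-yl]ethynyl}trimethylsilane
Conditions: Me2Zn, Pd(PPh3)4 (5 mol %), THF, 0 °C → rt
Reagents that add atoms: dimethylzinc, C[Zn]C
Why: Negishi cross-coupling of the enol triflate with Me2Zn installs the ring methyl group on the trisubstituted alkene; acetal and silylalkyne are inert and the stereocentres are untouched.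

Step 7
Reactants: 12 {[(1R,5S)-5-(dimethoxymethyl)-4-methylcyclopent-3-en-1-yl]ethynyl}trimethylsilane
Product: 13 (1S,5R)-2-methyl-5-[(trimethylsilyl)ethynyl]cyclopent-2-ene-1-carbaldehyde
Conditions: LiBF4, MeCN–H2O (98:2), rt
Reagents that add atoms: water, O
Why: Mild Lewis acid-assisted acetal hydrolysis unmasks the β,γ-unsaturated aldehyde without epimerising C1 or moving the double bond into conjugation; 13 is used without storage.

**Side-chain fragment (steps 8–15)**

Step 8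
Reactants: 14 propanoyl chloride
Product: 15 (R)-4-benzyl-3-propanoyloxazolidin-2-one
Conditions: (R)-4-benzyloxazolidin-2-one, n-BuLi, THF, −78 °C; then 14, −78 → 0 °C
Reagents that add atoms: (R)-4-benzyloxazolidin-2-one, O=C1N[C@H](Cc2ccccc2)CO1
Why: N-acylation of the lithiated Evans auxiliary with the acid chloride (imide formation).

Step 9
Reactants: 16 4-methylpent-3-en-1-ol
Product: 17 4-methylpent-3-enal
Conditions: Dess–Martin periodinane, NaHCO3, CH2Cl2, 0 °C
Reagents that add atoms: none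
Why: Buffered Dess–Martin oxidation gives the β,γ-unsaturated aldehyde without isomerisation to the conjugated enal; it is used at once.

Step 10
Reactants: 15 (R)-4-benzyl-3-propanoyloxazolidin-2-one; 17 4-methylpent-3-enal
Product: 19 (R)-4-benzyl-3-[(2R,3S)-3-hydroxy-2,6-dimethylhept-5-enoyl]oxazolidin-2-one, via boron enolate 18 (not isolated)
Conditions: Bu2BOTf, i-Pr2NEt, CH2Cl2, −78 → 0 °C; 17, −78 → 0 °C; pH 7 buffer, MeOH, H2O2
Reagents that add atoms: dibutylboron trifluoromethanesulfonate, CCCCB(CCCC)OS(=O)(=O)C(F)(F)F (boron group of 18 only)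
Why: Evans syn-aldol reaction: the Z-boron enolate reacts through a Zimmerman–Traxler chair with the benzyl group blocking one enolate face, giving the 2R,3S syn adduct, i.e. the methyl- and oxygen-bearing stereocentres of the side chain.

Step 11
Reactants: 19 (R)-4-benzyl-3-[(2R,3S)-3-hydroxy-2,6-dimethylhept-5-enoyl]oxazolidin-2-one
Product: 20 (R)-4-benzyl-3-{(2R,3S)-2,6-dimethyl-3-[(triethylsilyl)oxy]hept-5-enoyl}oxazolidin-2-one
Conditions: TESOTf, 2,6-lutidine, CH2Cl2, −78 °C
Reagents that add atoms: triethylsilyl trifluoromethanesulfonate, CC[Si](CC)(CC)OS(=O)(=O)C(F)(F)F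
Why: O-silylation of the aldol hydroxyl blocks retro-aldol cleavage in the following steps.

Step 12
Reactants: 20 (R)-4-benzyl-3-{(2R,3S)-2,6-dimethyl-3-[(triethylsilyl)oxy]hept-5-enoyl}oxazolidin-2-one
Product: 21 (2S,3S)-2,6-dimethyl-3-[(triethylsilyl)oxy]hept-5-en-1-ol
Conditions: LiBH4, MeOH (1 equiv), THF, 0 °C
Reagents that add atoms: none
Why: Reductive cleavage of the N-acyl oxazolidinone with LiBH4 gives the primary alcohol and releases the auxiliary without epimerising the α-carbon (the C2 descriptor changes along 19–22 are priority changes only).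

Step 13
Reactants: 21 (2S,3S)-2,6-dimethyl-3-[(triethylsilyl)oxy]hept-5-en-1-ol
Product: 22 (2R,3S)-2,6-dimethyl-3-[(triethylsilyl)oxy]hept-5-enal
Conditions: Dess–Martin periodinane, NaHCO3, CH2Cl2, 0 °C
Reagents that add atoms: none
Why: Dess–Martin oxidation gives the α-chiral aldehyde under non-epimerising conditions; it is used directly.

Step 14
Reactants: 22 (2R,3S)-2,6-dimethyl-3-[(triethylsilyl)oxy]hept-5-enal
Product: 24 (4S,5S)-4,8-dimethyl-5-[(triethylsilyl)oxy]nona-1,7-dien-3-yl methyl carbonate (both C3 epimers), via magnesium alkoxide 23 (not isolated)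
Conditions: CH2=CHMgBr, THF, −78 °C; then ClCO2Me, −78 → 0 °C
Reagents that add atoms: vinylmagnesium bromide, C=C[Mg]Br; methyl chloroformate, COC(Cl)=O
Why: Grignard addition and acylation of the alkoxide in the same flask give the allylic carbonate; the new carbinol centre need not be controlled because it becomes sp2 in step 15.

Step 15
Reactants: 24 (4S,5S)-4,8-dimethyl-5-[(triethylsilyl)oxy]nona-1,7-dien-3-yl methyl carbonate (both C3 epimers)
Product: 25 2-{(2E,4S,5S)-4,8-dimethyl-5-[(triethylsilyl)oxy]nona-2,7-dien-1-yl}-4,4,5,5-tetramethyl-1,3,2-dioxaborolane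
Conditions: B2pin2, Pd2(dba)3 (2.5 mol %), DMSO, 50 °C
Reagents that add atoms: bis(pinacolato)diboron, CC1(C)OB(OC1(C)C)B1OC(C)(C)C(C)(C)O1
Why: Palladium-catalysed Miyaura borylation of the allylic carbonate goes through a π-allylpalladium species that is borylated at the unsubstituted terminus, giving the linear E-allylboronate from both carbinol epimers.

**Union and end game (steps 16–23)**

Step 16
Reactants: 13 (1S,5R)-2-methyl-5-[(trimethylsilyl)ethynyl]cyclopent-2-ene-1-carbaldehyde; 25 2-{(2E,4S,5S)-4,8-dimethyl-5-[(triethylsilyl)oxy]nona-2,7-dien-1-yl}-4,4,5,5-tetramethyl-1,3,2-dioxaborolane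
Product: 26 (1R,2S,3S,4S)-2-ethenyl-3,7-dimethyl-1-{(1S,5R)-2-methyl-5-[(trimethylsilyl)ethynyl]cyclopent-2-en-1-yl}-4-[(triethylsilyl)oxy]oct-6-en-1-ol
Conditions: (R)-TRIP [(R)-3,3′-bis(2,4,6-triisopropylphenyl)-1,1′-binaphthyl-2,2′-diyl hydrogen phosphate] (10 mol %), 4 Å molecular sieves, toluene, −30 → 0 °C; aqueous NaHCO3 work-up
Reagents that add atoms: none
Why: Chiral phosphoric acid-catalysed allylboration: the E-γ-substituted allylboronate reacts through a closed chair transition state, so the new C1–C2 pair is anti (hydroxyl anti to the branched chain with the vinyl group in the backbone), while (R)-TRIP selects the aldehyde face that gives 1R (the sense it shows with simple aldehydes) and has to override any Felkin preference of 13; this sets future C4 and C5.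

Step 17
Reactants: 26 (1R,2S,3S,4S)-2-ethenyl-3,7-dimethyl-1-{(1S,5R)-2-methyl-5-[(trimethylsilyl)ethynyl]cyclopent-2-en-1-yl}-4-[(triethylsilyl)oxy]oct-6-en-1-ol
Product: 27 tert-butyl({(1R,2S,3S,4S)-2-ethenyl-3,7-dimethyl-1-[(1S,5R)-2-methyl-5-[(trimethylsilyl)ethynyl]cyclopent-2-en-1-yl]-4-[(triethylsilyl)oxy]oct-6-en-1-yl}oxy)dimethylsilane
Conditions: TBSOTf, 2,6-lutidine, CH2Cl2, 0 °C → rt
Reagents that add atoms: tert-butyldimethylsilyl trifluoromethanesulfonate, CC(C)(C)[Si](C)(C)OS(=O)(=O)C(F)(F)F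
Why: Silylation of the hindered secondary alcohol with the reactive silyl triflate; TBS is chosen so that this ether outlasts the two triethylsilyl ethers in step 21.

Step 18
Reactants: 27 tert-butyl({(1R,2S,3S,4S)-2-ethenyl-3,7-dimethyl-1-[(1S,5R)-2-methyl-5-[(trimethylsilyl)ethynyl]cyclopent-2-en-1-yl]-4-[(triethylsilyl)oxy]oct-6-en-1-yl}oxy)dimethylsilane
Product: 29 (3S,4R)-4-[(tert-butyldimethylsilyl)oxy]-4-[(1S,5R)-5-ethynyl-2-methylcyclopent-2-en-1-yl]-3-{(2S,3S)-6-methyl-3-[(triethylsilyl)oxy]hept-5-en-2-yl}butan-1-ol, via alkylborane 28 (not isolated)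
Conditions: 9-BBN, THF, 0 °C → rt; then NaOH, H2O2, MeOH–THF, 0 °C → rt
Reagents that add atoms: hydrogen peroxide, OO; 9-borabicyclo[3.3.1]nonane, B1C2CCCC1CCC2 (boron group of 28 only)
Why: Anti-Markovnikov hydroboration–oxidation: 9-BBN adds only to the monosubstituted alkene (the trisubstituted alkenes and the silylalkyne are far slower), and the basic methanolic oxidative work-up also cleaves the alkynyl C–Si bond, giving the primary alcohol and the terminal alkyne without touching a stereocentre.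

Step 19
Reactants: 29 (3S,4R)-4-[(tert-butyldimethylsilyl)oxy]-4-[(1S,5R)-5-ethynyl-2-methylcyclopent-2-en-1-yl]-3-{(2S,3S)-6-methyl-3-[(triethylsilyl)oxy]hept-5-en-2-yl}butan-1-ol
Product: 30 (3S,4R)-4-[(tert-butyldimethylsilyl)oxy]-4-[(1S,5R)-5-ethynyl-2-methylcyclopent-2-en-1-yl]-3-{(2S,3S)-6-methyl-3-[(triethylsilyl)oxy]hept-5-en-2-yl}butanal
Conditions: Dess–Martin periodinane, NaHCO3, CH2Cl2, 0 °C
Reagents that add atoms: none
Why: Dess–Martin oxidation of the primary alcohol to the aldehyde; silyl ethers, alkyne and alkenes are inert and the aldehyde has no α-stereocentre.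

Step 20
Reactants: 30 (3S,4R)-4-[(tert-butyldimethylsilyl)oxy]-4-[(1S,5R)-5-ethynyl-2-methylcyclopent-2-en-1-yl]-3-{(2S,3S)-6-methyl-3-[(triethylsilyl)oxy]hept-5-en-2-yl}butanal
Product: 31 tert-butyldimethyl({(3aS,4R,5S,7R,8aR)-3-methyl-8-methylidene-5-[(2S,3S)-6-methyl-3-[(triethylsilyl)oxy]hept-5-en-2-yl]-7-[(triethylsilyl)oxy]-1,3a,4,5,6,7,8,8a-octahydroazulen-4-yl}oxy)silane
Conditions: Ni(cod)2 (10 mol %), trans-1,3-bis(2,6-diethylphenyl)-4,5-diphenyl-4,5-dihydro-1H-imidazol-3-ium tetrafluoroborate (L*·HBF4, 10 mol %, enantiomer giving the 7R silyl ether), KOtBu (10 mol %), Et3SiH (3 equiv), THF, rt, slow addition of 30 (final 0.01 M)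
Reagents that add atoms: triethylsilane, CC[SiH](CC)CC
Why: Proposed new method: nickel-catalysed reductive cyclisation of a terminal ynal to a seven-membered ring with ligand-controlled configuration of the new carbinol; zerovalent nickel bearing the C2-symmetric carbene L* couples alkyne and aldehyde by oxidative cyclisation to an oxanickelacyclopentene in which C–C bond formation at the internal alkyne carbon is enforced by the tether (the other mode would need an E-cyclooctene), then σ-bond metathesis with Et3SiH and C–H reductive elimination release the exo-methylene allylic silyl ether and zerovalent nickel; the aldehyde face is chosen in the oxidative cyclisation, where the ligand enantiomer used is expected to favour Si-face addition (7R) with the C4 and C5 substituents pseudo-equatorial on the forming ring, the trans ring fusion being fixed beforehand; closest known reaction type: nickel/phosphine or nickel/NHC reductive cyclisation of ynals with silanes (known for five- and six-membered rings and macrocycles) and the enantioselective intermolecular aldehyde–alkyne reductive coupling with chiral NHC ligands.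

Step 21
Reactants: 31 tert-butyldimethyl({(3aS,4R,5S,7R,8aR)-3-methyl-8-methylidene-5-[(2S,3S)-6-methyl-3-[(triethylsilyl)oxy]hept-5-en-2-yl]-7-[(triethylsilyl)oxy]-1,3a,4,5,6,7,8,8a-octahydroazulen-4-yl}oxy)silane
Product: 32 (3aS,4R,5S,7R,8aR)-4-[(tert-butyldimethylsilyl)oxy]-5-[(2S,3S)-3-hydroxy-6-methylhept-5-en-2-yl]-3-methyl-8-methylidene-1,3a,4,5,6,7,8,8a-octahydroazulen-7-ol
Conditions: PPTS (cat.), MeOH–CH2Cl2, 0 °C
Reagents that add atoms: none
Why: Acid-catalysed methanolysis cleaves the two triethylsilyl ethers selectively, the hindered secondary TBS ether at C4 being much slower (selective desilylation).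

Step 22
Reactants: 32 (3aS,4R,5S,7R,8aR)-4-[(tert-butyldimethylsilyl)oxy]-5-[(2S,3S)-3-hydroxy-6-methylhept-5-en-2-yl]-3-methyl-8-methylidene-1,3a,4,5,6,7,8,8a-octahydroazulen-7-ol
Product: 33 (2S,3S)-2-{(3aS,4R,5S,7R,8aR)-7-acetoxy-4-[(tert-butyldimethylsilyl)oxy]-3-methyl-8-methylidene-1,3a,4,5,6,7,8,8a-octahydroazulen-5-yl}-6-methylhept-5-en-3-yl acetate
Conditions: Ac2O, DMAP, pyridine, CH2Cl2, rt
Reagents that add atoms: acetic anhydride, CC(=O)OC(C)=O
Why: DMAP-catalysed acetylation of both free secondary alcohols with retention of configuration.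

Step 23
Reactants: 33 (2S,3S)-2-{(3aS,4R,5S,7R,8aR)-7-acetoxy-4-[(tert-butyldimethylsilyl)oxy]-3-methyl-8-methylidene-1,3a,4,5,6,7,8,8a-octahydroazulen-5-yl}-6-methylhept-5-en-3-yl acetate
Product: 34 (2S,3S)-2-[(3aS,4R,5S,7R,8aR)-7-acetoxy-4-hydroxy-3-methyl-8-methylidene-1,3a,4,5,6,7,8,8a-octahydroazulen-5-yl]-6-methylhept-5-en-3-yl acetate (CNP0151479.2)
Conditions: HF·pyridine, pyridine–THF, 0 °C → rt
Reagents that add atoms: none
Why: Fluoride-mediated cleavage of the TBS ether (desilylation) frees the C4 hydroxyl; buffered HF·pyridine leaves the two acetates and the allylic system intact.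

**Compound list**

1 | (S)-4-hydroxycyclopent-2-en-1-one | O=C1C=C[C@@H](O)C1 | starting material
2 | (S)-4-[(tert-butyldimethylsilyl)oxy]cyclopent-2-en-1-one | O=C1C=C[C@@H](O[Si](C)(C)C(C)(C)C)C1 | intermediate
3 | ethynyltrimethylsilane | C#C[Si](C)(C)C | starting material
4 | lithium (trimethylsilyl)acetylide | [Li]C#C[Si](C)(C)C | intermediate
5 | bromo[(trimethylsilyl)ethynyl]zinc | Br[Zn]C#C[Si](C)(C)C | intermediate
6 | tert-butyl({(3R,4S)-4-[(tert-butyldimethylsilyl)oxy]-3-[(trimethylsilyl)ethynyl]cyclopent-1-en-1-yl}oxy)dimethylsilane | CC(C)(C)[Si](C)(C)OC1=C[C@H](C#C[Si](C)(C)C)[C@@H](O[Si](C)(C)C(C)(C)C)C1 | intermediate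
7 | (2R,3R,4S)-4-[(tert-butyldimethylsilyl)oxy]-2-(dimethoxymethyl)-3-[(trimethylsilyl)ethynyl]cyclopentan-1-one | COC(OC)[C@@H]1C(=O)C[C@H](O[Si](C)(C)C(C)(C)C)[C@H]1C#C[Si](C)(C)C | intermediate
8 | (4R,5R)-5-(dimethoxymethyl)-4-[(trimethylsilyl)ethynyl]cyclopent-2-en-1-one | COC(OC)[C@@H]1C(=O)C=C[C@H]1C#C[Si](C)(C)C | intermediate
9 | {[(4R,5S)-5-(dimethoxymethyl)-4-[(trimethylsilyl)ethynyl]cyclopent-1-en-1-yl]oxy}dimethyl(phenyl)silane | COC(OC)[C@@H]1C(O[Si](C)(C)c2ccccc2)=CC[C@H]1C#C[Si](C)(C)C | intermediate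
10 | lithium (4R,5S)-5-(dimethoxymethyl)-4-[(trimethylsilyl)ethynyl]cyclopent-1-en-1-olate | COC(OC)[C@@H]1C([O-])=CC[C@H]1C#C[Si](C)(C)C.[Li+] | intermediate
11 | (4R,5S)-5-(dimethoxymethyl)-4-[(trimethylsilyl)ethynyl]cyclopent-1-en-1-yl trifluoromethanesulfonate | COC(OC)[C@@H]1C(OS(=O)(=O)C(F)(F)F)=CC[C@H]1C#C[Si](C)(C)C | intermediate
12 | {[(1R,5S)-5-(dimethoxymethyl)-4-methylcyclopent-3-en-1-yl]ethynyl}trimethylsilane | COC(OC)[C@@H]1C(C)=CC[C@H]1C#C[Si](C)(C)C | intermediate
13 | (1S,5R)-2-methyl-5-[(trimethylsilyl)ethynyl]cyclopent-2-ene-1-carbaldehyde | O=C[C@@H]1C(C)=CC[C@H]1C#C[Si](C)(C)C | intermediate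
14 | propanoyl chloride | CCC(Cl)=O | starting material
15 | (R)-4-benzyl-3-propanoyloxazolidin-2-one | CCC(=O)N1[C@H](Cc2ccccc2)COC1=O | intermediate
16 | 4-methylpent-3-en-1-ol | CC(C)=CCCO | starting material
17 | 4-methylpent-3-enal | CC(C)=CCC=O | intermediate
18 | (Z)-dibutylboron enolate of 15 | C/C=C(\OB(CCCC)CCCC)N1[C@H](Cc2ccccc2)COC1=O | intermediate
19 | (R)-4-benzyl-3-[(2R,3S)-3-hydroxy-2,6-dimethylhept-5-enoyl]oxazolidin-2-one | O=C(N1[C@H](Cc2ccccc2)COC1=O)[C@H](C)[C@H](CC=C(C)C)O | intermediate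
20 | (R)-4-benzyl-3-{(2R,3S)-2,6-dimethyl-3-[(triethylsilyl)oxy]hept-5-enoyl}oxazolidin-2-one | O=C(N1[C@H](Cc2ccccc2)COC1=O)[C@H](C)[C@H](CC=C(C)C)O[Si](CC)(CC)CC | intermediate
21 | (2S,3S)-2,6-dimethyl-3-[(triethylsilyl)oxy]hept-5-en-1-ol | OC[C@H](C)[C@H](CC=C(C)C)O[Si](CC)(CC)CC | intermediate
22 | (2R,3S)-2,6-dimethyl-3-[(triethylsilyl)oxy]hept-5-enal | O=C[C@H](C)[C@H](CC=C(C)C)O[Si](CC)(CC)CC | intermediate
23 | bromomagnesium (4S,5S)-4,8-dimethyl-5-[(triethylsilyl)oxy]nona-1,7-dien-3-olate (both C3 epimers) | C=CC(O[Mg]Br)[C@H](C)[C@H](CC=C(C)C)O[Si](CC)(CC)CC | intermediate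
24 | (4S,5S)-4,8-dimethyl-5-[(triethylsilyl)oxy]nona-1,7-dien-3-yl methyl carbonate (both C3 epimers) | C=CC(OC(=O)OC)[C@H](C)[C@H](CC=C(C)C)O[Si](CC)(CC)CC | intermediate
25 | 2-{(2E,4S,5S)-4,8-dimethyl-5-[(triethylsilyl)oxy]nona-2,7-dien-1-yl}-4,4,5,5-tetramethyl-1,3,2-dioxaborolane | CC1(C)OB(C/C=C/[C@H](C)[C@H](CC=C(C)C)O[Si](CC)(CC)CC)OC1(C)C | intermediate
26 | (1R,2S,3S,4S)-2-ethenyl-3,7-dimethyl-1-{(1S,5R)-2-methyl-5-[(trimethylsilyl)ethynyl]cyclopent-2-en-1-yl}-4-[(triethylsilyl)oxy]oct-6-en-1-ol | C=C[C@@H]([C@H](C)[C@H](CC=C(C)C)O[Si](CC)(CC)CC)[C@@H](O)[C@@H]1C(C)=CC[C@H]1C#C[Si](C)(C)C | intermediate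
27 | tert-butyl({(1R,2S,3S,4S)-2-ethenyl-3,7-dimethyl-1-[(1S,5R)-2-methyl-5-[(trimethylsilyl)ethynyl]cyclopent-2-en-1-yl]-4-[(triethylsilyl)oxy]oct-6-en-1-yl}oxy)dimethylsilane | C=C[C@@H]([C@H](C)[C@H](CC=C(C)C)O[Si](CC)(CC)CC)[C@@H](O[Si](C)(C)C(C)(C)C)[C@@H]1C(C)=CC[C@H]1C#C[Si](C)(C)C | intermediate
28 | 9-{(3S,4R)-4-[(tert-butyldimethylsilyl)oxy]-4-[(1S,5R)-2-methyl-5-[(trimethylsilyl)ethynyl]cyclopent-2-en-1-yl]-3-[(2S,3S)-6-methyl-3-[(triethylsilyl)oxy]hept-5-en-2-yl]butyl}-9-borabicyclo[3.3.1]nonane | B1(CC[C@@H]([C@H](C)[C@H](CC=C(C)C)O[Si](CC)(CC)CC)[C@@H](O[Si](C)(C)C(C)(C)C)[C@@H]3C(C)=CC[C@H]3C#C[Si](C)(C)C)C2CCCC1CCC2 | intermediate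
29 | (3S,4R)-4-[(tert-butyldimethylsilyl)oxy]-4-[(1S,5R)-5-ethynyl-2-methylcyclopent-2-en-1-yl]-3-{(2S,3S)-6-methyl-3-[(triethylsilyl)oxy]hept-5-en-2-yl}butan-1-ol | OCC[C@@H]([C@H](C)[C@H](CC=C(C)C)O[Si](CC)(CC)CC)[C@@H](O[Si](C)(C)C(C)(C)C)[C@@H]1C(C)=CC[C@H]1C#C | intermediate
30 | (3S,4R)-4-[(tert-butyldimethylsilyl)oxy]-4-[(1S,5R)-5-ethynyl-2-methylcyclopent-2-en-1-yl]-3-{(2S,3S)-6-methyl-3-[(triethylsilyl)oxy]hept-5-en-2-yl}butanal | O=CC[C@@H]([C@H](C)[C@H](CC=C(C)C)O[Si](CC)(CC)CC)[C@@H](O[Si](C)(C)C(C)(C)C)[C@@H]1C(C)=CC[C@H]1C#C | intermediate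
31 | tert-butyldimethyl({(3aS,4R,5S,7R,8aR)-3-methyl-8-methylidene-5-[(2S,3S)-6-methyl-3-[(triethylsilyl)oxy]hept-5-en-2-yl]-7-[(triethylsilyl)oxy]-1,3a,4,5,6,7,8,8a-octahydroazulen-4-yl}oxy)silane | C=C1[C@H](O[Si](CC)(CC)CC)C[C@@H]([C@H](C)[C@H](CC=C(C)C)O[Si](CC)(CC)CC)[C@@H](O[Si](C)(C)C(C)(C)C)[C@@H]2C(C)=CC[C@@H]12 | intermediate
32 | (3aS,4R,5S,7R,8aR)-4-[(tert-butyldimethylsilyl)oxy]-5-[(2S,3S)-3-hydroxy-6-methylhept-5-en-2-yl]-3-methyl-8-methylidene-1,3a,4,5,6,7,8,8a-octahydroazulen-7-ol | C=C1[C@H](O)C[C@@H]([C@H](C)[C@H](CC=C(C)C)O)[C@@H](O[Si](C)(C)C(C)(C)C)[C@@H]2C(C)=CC[C@@H]12 | intermediate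
33 | (2S,3S)-2-{(3aS,4R,5S,7R,8aR)-7-acetoxy-4-[(tert-butyldimethylsilyl)oxy]-3-methyl-8-methylidene-1,3a,4,5,6,7,8,8a-octahydroazulen-5-yl}-6-methylhept-5-en-3-yl acetate | C=C1[C@H](OC(C)=O)C[C@@H]([C@H](C)[C@H](CC=C(C)C)OC(C)=O)[C@@H](O[Si](C)(C)C(C)(C)C)[C@@H]2C(C)=CC[C@@H]12 | intermediate
34 | (2S,3S)-2-[(3aS,4R,5S,7R,8aR)-7-acetoxy-4-hydroxy-3-methyl-8-methylidene-1,3a,4,5,6,7,8,8a-octahydroazulen-5-yl]-6-methylhept-5-en-3-yl acetate | C=C1[C@H](OC(C)=O)C[C@@H]([C@H](C)[C@H](CC=C(C)C)OC(C)=O)[C@@H](O)[C@@H]2C(C)=CC[C@@H]12 | target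

**Step count and risks**

Total step count: 23. Longest linear sequence: 15 steps (steps 1–7 then 16–23; the branch through steps 9–15 then 16–23 is equally long), i.e. 15 of 23.

Steps most likely to fail:

Step 20 (the proposed new ring closure). Risks are the untested ring size, competing aldehyde hydrosilylation and the wrong C7 epimer. The fallback uses known chemistry, sets out from 29 and returns at 32. 29 is silylated at the primary hydroxyl (Et3SiCl, imidazole, CH2Cl2) to the bis(triethylsilyl) ether F1. Haloboration of the terminal alkyne with B-iodo-9-BBN (pentane, −20 °C) and protonolysis with AcOH gives the 2-iodoalkene F2. Swern oxidation ((COCl)2, DMSO, then Et3N, −78 → −30 °C) turns the primary triethylsilyl ether directly into the iodo aldehyde F3. Intramolecular Nozaki–Hiyama–Kishi coupling (CrCl2, NiCl2 (1 mol %), DMSO–THF, high dilution) closes the seven-membered ring to the allylic alcohol F4, whose C7 epimers are separated by chromatography. PPTS in MeOH then removes the remaining triethylsilyl group and gives 32.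

Step 16 (fragment union). Both partners are hindered, and the catalyst may have to work against the substrate's own facial preference. The fallback sets out from 22 (and uses 13) and returns at 26. Addition of CH2=CHMgBr to 22 with aqueous work-up gives the allylic alcohol F5. PPh3/CBr4 (CH2Cl2, 0 °C) converts it with allylic transposition into the primary E-allylic bromide F6; any secondary bromide gives the same allylchromium species. CrCl2 (THF, 0 °C, with a chiral sulfonamide ligand of the Kishi type for facial control) then adds the allylchromium reagent to 13 through the usual chair transition state, which is anti-selective whatever the bromide geometry, and gives 26 after chromatography.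

Step 2 (conjugate alkynylation). Risks are 1,2-addition and loss of the γ-silyloxy group under the silyl triflate. The fallback sets out from 2 and 3 and returns at 7. 3 is lithiated (n-BuLi) and transmetalated with Me2AlCl to the alkynylalane F7. Conjugate addition to 2 catalysed by zerovalent nickel made from Ni(acac)2 and i-Bu2AlH (Et2O, −5 °C) gives the aluminium enolate, again anti to the silyloxy group, which is silylated in the flask with TMSOTf to the trimethylsilyl enol ether F8. F8 reacts with HC(OMe)3/TMSOTf as 6 does and gives 7.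

**Further compounds**

F1 | step 20 | tert-butyl({(1R,2S)-1-[(1S,5R)-5-ethynyl-2-methylcyclopent-2-en-1-yl]-2-[(2S,3S)-6-methyl-3-[(triethylsilyl)oxy]hept-5-en-2-yl]-4-[(triethylsilyl)oxy]butyl}oxy)dimethylsilane | CC[Si](CC)(CC)OCC[C@@H]([C@H](C)[C@H](CC=C(C)C)O[Si](CC)(CC)CC)[C@@H](O[Si](C)(C)C(C)(C)C)[C@@H]1C(C)=CC[C@H]1C#C
F2 | step 20 | tert-butyl({(1R,2S)-1-[(1S,5R)-5-(1-iodoethenyl)-2-methylcyclopent-2-en-1-yl]-2-[(2S,3S)-6-methyl-3-[(triethylsilyl)oxy]hept-5-en-2-yl]-4-[(triethylsilyl)oxy]butyl}oxy)dimethylsilane | CC[Si](CC)(CC)OCC[C@@H]([C@H](C)[C@H](CC=C(C)C)O[Si](CC)(CC)CC)[C@@H](O[Si](C)(C)C(C)(C)C)[C@@H]1C(C)=CC[C@H]1C(I)=C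
F3 | step 20 | (3S,4R)-4-[(tert-butyldimethylsilyl)oxy]-4-[(1S,5R)-5-(1-iodoethenyl)-2-methylcyclopent-2-en-1-yl]-3-{(2S,3S)-6-methyl-3-[(triethylsilyl)oxy]hept-5-en-2-yl}butanal | O=CC[C@@H]([C@H](C)[C@H](CC=C(C)C)O[Si](CC)(CC)CC)[C@@H](O[Si](C)(C)C(C)(C)C)[C@@H]1C(C)=CC[C@H]1C(I)=C
F4 | step 20 | (3aS,4R,5S,7R,8aR)-4-[(tert-butyldimethylsilyl)oxy]-3-methyl-8-methylidene-5-{(2S,3S)-6-methyl-3-[(triethylsilyl)oxy]hept-5-en-2-yl}-1,3a,4,5,6,7,8,8a-octahydroazulen-7-ol | C=C1[C@H](O)C[C@@H]([C@H](C)[C@H](CC=C(C)C)O[Si](CC)(CC)CC)[C@@H](O[Si](C)(C)C(C)(C)C)[C@@H]2C(C)=CC[C@@H]12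
F5 | step 16 | (4S,5S)-4,8-dimethyl-5-[(triethylsilyl)oxy]nona-1,7-dien-3-ol (both C3 epimers) | C=CC(O)[C@H](C)[C@H](CC=C(C)C)O[Si](CC)(CC)CC
F6 | step 16 | {[(5S,6S,7E)-9-bromo-2,6-dimethylnona-2,7-dien-5-yl]oxy}triethylsilane | BrC/C=C/[C@H](C)[C@H](CC=C(C)C)O[Si](CC)(CC)CC
F7 | step 2 | dimethyl[(trimethylsilyl)ethynyl]aluminium | C[Al](C)C#C[Si](C)(C)C
F8 | step 2 | trimethyl({(3R,4S)-4-[(tert-butyldimethylsilyl)oxy]-3-[(trimethylsilyl)ethynyl]cyclopent-1-en-1-yl}oxy)silane | C[Si](C)(C)OC1=C[C@H](C#C[Si](C)(C)C)[C@@H](O[Si](C)(C)C(C)(C)C)C1
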